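The target was already the larger product at the first reading of Tuesday's run, and how much larger was the quantity I carried through these flasks.

| setting | Tuesday's | Sunday's | teal | blue |
|---|---|---|---|---|
| starting material | 1.5 M | 1.5 M | 3.0 M | 3.0 M |
| temperature | 50 °C | 72 °C |  |  |
| remark | run made earlier | run made earlier | at 40 °C throughout | at 40 °C until 3.0 min, from then on at 80 °C |
| time |  |  | 10 min | 10 min |

Tuesday's run (percent of the starting material charged)

| time / min | target / % | isomer of the product / % |
|---|---|---|
| 0.417 | 50 | 24 |
| 0.667 | 58 | 31 |
| 1.33 | 62 | 20 |
| 2.00 | 67 | 25 |
| 3.00 | 76 | 18 |
| 5.00 | 73 | 13 |

Sunday's run (percent of the starting material charged)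

| time / s | target / % | isomer of the product / % |
|---|---|---|
| 10.0 | 75 | 9 |
| 12.0 | 78 | 10 |
| 25.0 | 81 | 6 |
| 40.0 | 83 | 6 |
| 60.0 | 82 | 5 |
| 90.0 | 84 | 9 |

(scatter of a reading: 2 percentage points)

- on the list of suspects stand: starting material <-> target; starting material <-> isomer of the product

- the winner by share of target in all that became target or isomer of the product; "neither" if no more than 2 percentage points parts them (teal / blue / neither)
- share of target in all that became target or isomer of the product, teal
- share of target in all that became target or isomer of the product, blue

My zero of the scale was the even split, a product ratio [target]/[isomer of the product] of one, which two equal forward steps would give. Against it I defined the early ratio, the product ratio while the starting material is first being shared out and little has yet gone back. Pooling the first two readings of Tuesday's run, I read it as 1.96.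

I took the run in three stages. In the first instants, I reasoned, both forward steps draw on the starting material and the target step takes the larger part: kinetic control. In the middle, the isomer of the product in Tuesday's run fell from 31 % at 0.667 min to 13 % at 5.00 min, while the target rose from 58 % to 73 %, so I read the isomer as returning through the starting material. The product ratio there had reached 5.62. At the end stood thermodynamic control: Sunday's readings from 25.0 s on pooled to a late ratio of 12.7.

Teal, colder than Tuesday's run, should therefore have climbed slowly from the early ratio, which I carried to 40 °C unchanged for want of a reading there. Blue had 7.00 min above Sunday's temperature, far longer than Sunday's run needed, so I expected it near the late ratio.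

The forecast said blue, with 75 % for teal and 92 % for blue: “Both runs show the isomer forming quickly and then draining back through the starting material to the target.”

The flasks gave 73.3 % for teal and 94.6 % for blue, so blue won.

    starting material ⇌ target (K = 6.80, k = 0.0120 s⁻¹, Ea = 96.0 kJ mol⁻¹, ΔH = 5.00 kJ mol⁻¹)
    starting material ⇌ isomer of the product (K = 2.10, k = 0.00760 s⁻¹, Ea = 99.0 kJ mol⁻¹, ΔH = −34.0 kJ mol⁻¹)
    (constants at 40 °C)

At 10.0 min the product ratio stood at 2.75 in teal and 17.7 in blue, against the early 1.96. The temperature programme is the main reason for that gap: given blue's programme, teal's share of target rises from 73.3 % to 94.6 %. The repeat of teal at 15 °C still held 64 % of its charge as starting material at 10.0 min, with 23.0 % target and 13.3 % isomer of the product, a product ratio of 1.73, lower than the early ratio read at 50 °C.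

The numbers in the tables come from a simulation for an exercise.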